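You read your flask at 2.0 h. In the winter run, L and Z stand still within the scatter of 2 percentage points from 10.0 min on, so I reckon with an equilibrium. Your hunch is that equal charges run to the end. I reckon otherwise.

| flask | L | E | remark | time |
|---|---|---|---|---|
| summer | 6.7 × 10⁻⁴ M | 1 mM (in portions, 4) | run made earlier; portions every 4.0 s |  |
| midnight | 0.0015 M | 1 mM (in portions, 4) | run made earlier; portions every 4.0 s |  |
| winter | 0.0010 M | 1.5 mM (in portions, 4) | run made earlier; portions every 4.0 s |  |
| flask | 0.0010 M | 1.00 mM (in portions, 4) | the portions of E follow each other after 4.0 s, the first at the start | 2.0 h |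

| run | time / min | L / % | Z / % |
|---|---|---|---|
| summer | 15.0 | 2 | 95 |
| summer | 40.0 | 1 | 99 |
| summer | 80.0 | 0 | 97 |
| summer | 120 | 3 | 98 |
| midnight | 15.0 | 34 | 66 |
| midnight | 40.0 | 35 | 65 |
| midnight | 80.0 | 37 | 63 |
| midnight | 120 | 34 | 66 |
| winter | 10.0 | 1 | 98 |
| winter | 20.0 | 1 | 97 |
| winter | 50.0 | 0 | 98 |
| winter | 120 | 4 | 98 |

(readings scatter by 2 percentage points)

- Z is meant together with its D
- solid, in amounts per volume of the solution: D
- the numbers in the tables scatter with a standard deviation of 2 percentage points
- on the list of suspects stand: L + E <-> Z + Q; D <-> Z
- the reaction counts as stopped when no species that holds the L changes by six tenths of a point or more over the second half of the time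

* the state of affairs at 2.0 h: stopped, and by what, or still going (all of L has reacted / forward and back rates have come level / E has run out first / it is still moving)
* share of the L used up at 2.0 h
* Z at 2.0 h, in percent of the L charged

1. In the midnight run, E is the limiting reagent, 1 mM against 0.0015 M of L. Its charge allows 66.7% of L to react, and Z reads 65.0% on average.
2. Your flask stands at the crossing, with 1.00 mM of E against 0.0010 M of L. Neither reagent is the short one, so the equilibrium has to tell what stays.
3. I assume solid D stands by and holds dissolved Z still, so I leave c_Z out. In the winter run, L averages 1.50%, a rough reading against that scatter. The balance then gives 128 mM⁻¹ for c_Q/(c_L c_E), the resting quotient.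
4. In your flask c_L equals c_E and c_Q equals the L used, so the quotient gives c_L = 0.0847 mM. I commit to 91.5% of L used.

The forecast says forward and back rates have come level, on the ground that “The runs settle fast”, and it gives 92% of L used and Z at 92%.

The flask gives forward and back rates have come level, with 90.5% of L used and Z at 90.5%. At 2.00 h L stands at 9.51% and D at 50.5%, counted in Z.

    L + E ⇌ Z + Q (K = 40.0, k = 5600 M⁻¹ s⁻¹)
    D ⇌ Z, rate k2*(cs2 - [Z]) while solid is left; crystals form when [Z] > cs2 (solubility = 0.400 mM, k = 3.30 s⁻¹)

The quotient also shows how steep the crossing is. With E lowered to 0.914 mM, it gives 86.4%, a fall of 5.1 points, and the computed flask moves 5 points there.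

Now take a second flask with 6.0 × 10⁻⁴ M of E, where E is short again. The quotient gives 58.9% of L used, with 1.87% of E's charge left. The computed flask gives 58.6% of L used and 2.4% of E's charge left.

(Readings and results were computed from invented constants; scatter was added.)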